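**Retrosynthetic overview**
- Key disconnection: the C2–C1' bond between ring C and ring B, made last by C2–H zincation of 3,5,6,7,8-pentamethoxychromone and Negishi coupling with 1-iodo-2,4-dimethoxybenzene. This replaces the usual chalcone or 1,3-diketone cyclisation that carries ring B through the synthesis.
- Ring C is closed onto ring A from a 2-hydroxyaryl methoxymethyl ketone and a one-carbon formamide acetal; the 3-methoxy group arrives with the methoxyacetyl unit.
- The hydroxy ketone comes from 2,3,4,5-tetramethoxyphenol by O-acylation and Fries rearrangement; the phenol comes from 1,2,3,4-tetramethoxybenzene by ortho-lithiation, borylation and oxidation.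
- Ring order: ring A is bought, ring C is formed in step 3, ring B (bought) is attached in step 4.

Assumption: the target has no stereocentre and no hindered axis, so it is achiral and no stereocontrol is needed; 1,2,3,4-tetramethoxybenzene, methoxyacetyl chloride and 1-iodo-2,4-dimethoxybenzene are taken as catalogue compounds.

**Step 1**
Reactants: 1 1,2,3,4-tetramethoxybenzene
Product: 4 2,3,4,5-tetramethoxyphenol, via aryllithium 2 (not isolated), via dimethyl arylboronate 3 (not isolated)
Conditions: n-BuLi, TMEDA, THF, 0 °C; B(OMe)3, −78 °C → rt; then AcOH, 30 % H2O2, 0 °C → rt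
Reagents that add atoms: hydrogen peroxide, OO
Why: Directed ortho-metalation: the two ring C–H positions of 1 are equivalent and each lies ortho to a methoxy group, so one aryllithium forms, which is borylated and then oxidised with a 1,2-aryl shift from boron to oxygen (boronate oxidation) to the phenol; no stereocentre is formed.

**Step 2**
Reactants: 4 2,3,4,5-tetramethoxyphenol; 5 methoxyacetyl chloride
Product: 7 1-(2-hydroxy-3,4,5,6-tetramethoxyphenyl)-2-methoxyethan-1-one, via aryl methoxyacetate 6 (not isolated)
Conditions: BF3·OEt2 (solvent), 0 °C → 80 °C; then ice–water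
Reagents that add atoms: none
Why: O-Acylation followed by BF3-promoted Fries rearrangement: the acyl group can only move to the single unsubstituted ring carbon, which is ortho to the phenol oxygen and activated by ortho and para methoxy groups, and BF3 is too mild to cleave the aryl methyl ethers; no stereocentre is formed.

**Step 3**
Reactants: 7 1-(2-hydroxy-3,4,5,6-tetramethoxyphenyl)-2-methoxyethan-1-one
Product: 9 3,5,6,7,8-pentamethoxy-4H-chromen-4-one, via enaminone 8 (not isolated)
Conditions: Me2NCH(OMe)2, toluene, 100 °C; concentrate; then AcOH, 80 °C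
Reagents that add atoms: N,N-dimethylformamide dimethyl acetal, COC(OC)N(C)C
Why: Enaminone route to chromones: the activated α-methylene condenses with the formamide acetal, then in acid the phenol adds to the β-carbon (6-endo oxa-Michael addition) and dimethylamine is eliminated to aromatise ring C, which places the methoxy group at C3 and leaves C2–H free; no stereocentre is formed.

**Step 4**
Reactants: 9 3,5,6,7,8-pentamethoxy-4H-chromen-4-one; 10 1-iodo-2,4-dimethoxybenzene
Product: 12 2-(2,4-dimethoxyphenyl)-3,5,6,7,8-pentamethoxy-4H-chromen-4-one, via chromon-2-ylzinc chloride 11 (not isolated)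
Conditions: TMPZnCl·LiCl (TMP = 2,2,6,6-tetramethylpiperidide, 1.3 equiv), THF, 25 °C; then 10, Pd(OAc)2 (2 mol %), 2-dicyclohexylphosphino-2',6'-dimethoxybiphenyl (SPhos, 4 mol %), 60 °C
Reagents that add atoms: none
Why: Directed C–H zincation then Negishi cross-coupling: C2–H is the only sp2 C–H of 9 and is acidified by the ring oxygen, the conjugated carbonyl and the adjacent 3-methoxy group, the hindered zinc amide does not add to the pyranone, and the heteroarylzinc couples with the aryl iodide after its oxidative addition to zerovalent palladium; the product is achiral because the C2–C1' axis carries a single ortho substituent on ring B and rotates freely.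

**Compound list**
1 | 1,2,3,4-tetramethoxybenzene | COc1ccc(OC)c(OC)c1OC | starting material
2 | (2,3,4,5-tetramethoxyphenyl)lithium | [Li]c1cc(OC)c(OC)c(OC)c1OC | intermediate
3 | dimethyl (2,3,4,5-tetramethoxyphenyl)boronate | COB(OC)c1cc(OC)c(OC)c(OC)c1OC | intermediate
4 | 2,3,4,5-tetramethoxyphenol | COc1cc(O)c(OC)c(OC)c1OC | intermediate
5 | methoxyacetyl chloride | COCC(=O)Cl | starting material
6 | 2,3,4,5-tetramethoxyphenyl 2-methoxyacetate | COCC(=O)Oc1cc(OC)c(OC)c(OC)c1OC | intermediate
7 | 1-(2-hydroxy-3,4,5,6-tetramethoxyphenyl)-2-methoxyethan-1-one | COCC(=O)c1c(O)c(OC)c(OC)c(OC)c1OC | intermediate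
8 | (Z)-3-(dimethylamino)-1-(2-hydroxy-3,4,5,6-tetramethoxyphenyl)-2-methoxyprop-2-en-1-one (geometry drawn as expected; it is lost on cyclisation) | CO/C(=C\N(C)C)C(=O)c1c(O)c(OC)c(OC)c(OC)c1OC | intermediate
9 | 3,5,6,7,8-pentamethoxy-4H-chromen-4-one | COc1coc2c(OC)c(OC)c(OC)c(OC)c2c1=O | intermediate
10 | 1-iodo-2,4-dimethoxybenzene | COc1ccc(I)c(OC)c1 | starting material
11 | chloro(3,5,6,7,8-pentamethoxy-4-oxo-4H-chromen-2-yl)zinc (LiCl complex) | COc1c([Zn]Cl)oc2c(OC)c(OC)c(OC)c(OC)c2c1=O | intermediate
12 | 2-(2,4-dimethoxyphenyl)-3,5,6,7,8-pentamethoxy-4H-chromen-4-one (3,5,6,7,8,2',4'-heptamethoxyflavone, achiral) | COc1ccc(-c2oc3c(OC)c(OC)c(OC)c(OC)c3c(=O)c2OC)c(OC)c1 | target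

**Totals**
Total step count: 4. Longest linear sequence: 4 steps (1 → 4 → 7 → 9 → 12).

**Steps most likely to fail, with fallbacks**

Step 4 (key step). The electron-rich, 3-methoxy-substituted chromone may zincate incompletely, or the hindered coupling may be slow. The fallback sets out from 7 and comes back at 12, bypassing 9 and giving up the late C–H arylation. Phenol 7 is acylated with 2,4-dimethoxybenzoyl chloride (pyridine, DMAP, CH2Cl2) to give 2-(2-methoxyacetyl)-3,4,5,6-tetramethoxyphenyl 2,4-dimethoxybenzoate F1. LiN(SiMe3)2 in THF (−20 °C → rt) then brings about the Baker–Venkataraman O→C acyl shift to 1-(2,4-dimethoxyphenyl)-3-(2-hydroxy-3,4,5,6-tetramethoxyphenyl)-2-methoxypropane-1,3-dione F2, which is racemic and enolisable; its stereocentre disappears in the next operation. Cyclodehydration with catalytic H2SO4 in AcOH at 100 °C closes ring C and gives 12.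

Step 2. BF3 may cleave a methoxy group next to the new carbonyl, or the chelating methoxyacetyl ester may rearrange poorly. The fallback sets out from 4 and comes back at 7, replacing the electrophilic acylation by an anionic one with no Lewis acid. Phenol 4 is protected with chloromethyl methyl ether and i-Pr2NEt in CH2Cl2 as 1-(methoxymethoxy)-2,3,4,5-tetramethoxybenzene F3. n-BuLi in THF at 0 °C lithiates the single free ring position, between the acetal oxygen and a methoxy group, to give [2-(methoxymethoxy)-3,4,5,6-tetramethoxyphenyl]lithium F4. Addition of N-methoxy-N-methyl-2-methoxyacetamide gives 2-methoxy-1-[2-(methoxymethoxy)-3,4,5,6-tetramethoxyphenyl]ethan-1-one F5, and HCl in MeOH removes the acetal to give 7.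

Step 1. The very electron-rich phenol may be over-oxidised to a quinone by peroxide, or lithiation may be incomplete. The fallback sets out from 1 and comes back at 4, replacing metalation by electrophilic substitution and keeping the phenol masked while oxidant is present. Rieche formylation of 1 (Cl2CHOMe, TiCl4, CH2Cl2, 0 °C) gives 2,3,4,5-tetramethoxybenzaldehyde F6. Baeyer–Villiger oxidation with mCPBA in CH2Cl2 gives 2,3,4,5-tetramethoxyphenyl formate F7, and K2CO3 in MeOH cleaves the formate to give 4.

**Further compounds**
F1 | step 4 | 2-(2-methoxyacetyl)-3,4,5,6-tetramethoxyphenyl 2,4-dimethoxybenzoate | COCC(=O)c1c(OC(=O)c2ccc(OC)cc2OC)c(OC)c(OC)c(OC)c1OC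
F2 | step 4 | 1-(2,4-dimethoxyphenyl)-3-(2-hydroxy-3,4,5,6-tetramethoxyphenyl)-2-methoxypropane-1,3-dione (racemic) | COc1ccc(C(=O)C(OC)C(=O)c2c(O)c(OC)c(OC)c(OC)c2OC)c(OC)c1
F3 | step 2 | 1-(methoxymethoxy)-2,3,4,5-tetramethoxybenzene | COCOc1cc(OC)c(OC)c(OC)c1OC
F4 | step 2 | [2-(methoxymethoxy)-3,4,5,6-tetramethoxyphenyl]lithium | [Li]c1c(OCOC)c(OC)c(OC)c(OC)c1OC
F5 | step 2 | 2-methoxy-1-[2-(methoxymethoxy)-3,4,5,6-tetramethoxyphenyl]ethan-1-one | COCOc1c(C(=O)COC)c(OC)c(OC)c(OC)c1OC
F6 | step 1 | 2,3,4,5-tetramethoxybenzaldehyde | COc1cc(C=O)c(OC)c(OC)c1OC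
F7 | step 1 | 2,3,4,5-tetramethoxyphenyl formate | COc1cc(OC=O)c(OC)c(OC)c1OC
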